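(The constants come from no measurement.)

In a one-step world, starting material decays with one time constant, and the yield follows from time in the vessel over that constant; we look for that constant here.

| setting | Saturday's | Tuesday's | Sunday's | Thursday's |
|---|---|---|---|---|
| starting material | 0.30 M | 0.30 M (fed, over 40.0 s) | 0.30 M | 0.30 M |
| coupling partner | 2.00 equiv | 2.00 equiv | 2.00 equiv | 2.00 equiv |
| initiator | 3.5 mol% | 3.5 mol% | 3.5 mol% | 3.5 mol% |
| time | 80 s | 80 s |  |  |
| remark | a closed flask charged with all of it at once and left for 80 s | a stirred flask in which starting material is dosed at a steady rate over 40.0 s without added volume, worked up at 80 s | a single well-mixed tank run continuously and read at steady state, 80 s in it on average | one stirred flow tank at steady state, fed with the mixture as stated, mean residence time 400 s |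

    initiator → 2 initiating radical (k1 = 0.0016 s⁻¹)
    starting material + initiating radical → chain carrier (k2 = 1.3 × 10⁵ M⁻¹ s⁻¹)
    coupling partner + chain carrier ⇌ product + initiating radical (K3 = 0.12, k3 = 53000 M⁻¹ s⁻¹)
    2 chain carrier → ended chains A (k4 = 3 × 10⁶ M⁻¹ s⁻¹)
    2 initiating radical → ended chains B (k5 = 2 × 10⁸ M⁻¹ s⁻¹)

* order of the set-ups by the amount of product at the outlet or at the end, in percent of the starting material put in, highest first (Saturday's / Tuesday's / Sunday's / Thursday's)
* amount of product at the outlet or at the end, in percent of the starting material put in, Saturday's
* amount of product at the outlet or at the end, in percent of the starting material put in, Tuesday's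
* amount of product at the outlet or at the end, in percent of the starting material put in, Sunday's
* amount of product at the outlet or at the end, in percent of the starting material put in, Thursday's

- a species is counted by the starting material in it: one ended chains A counts as two
- for a step with 2 of a species take k times the square, and two of it per event
- the stated concentrations are those of everything mixed, before any reaction; amounts are the same in each set-up
- the feed brings no volume worth counting
- run time (Saturday's): 80 s

1. Freeze the initiator. Its rate constant times the run time is 0.128, so over the run we hold it at its charge, N = 0.01050 M.

2. Freeze the initiating radical, concentration r. The chain steps pass it on and hand it back, so we balance its making against its pairing, 2 initiating radical → ended chains B (k5 = 2 × 10⁸ M⁻¹ s⁻¹). That gives r = 2.90 × 10⁻⁷ M.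

3. Starting material then falls pseudo-first-order, with time constant τ = 26.5 s. Our number is the Damköhler number Da = 3.01, the time in the vessel over τ.

4. Read off, our figures are:
- Saturday's, closed flask, 1 − exp(−Da): 95.1%.
- Tuesday's, the same decay applied to a steady feed: 88.6%.
- Sunday's, tank, Da/(1 + Da): 75.1%.
- Thursday's, where the long stay thins the initiator, so Da becomes 11.8: 92.2%.

5. Is one number enough? With the third step at equilibrium and product equal to coupling partner, chain carrier stands 8.33 times above r. Its pairing then matches radical pairing, with a ratio of 1.04. So r sags late, and we expect our figures to run a few points high.

The forecast gives Saturday's > Thursday's > Tuesday's > Sunday's, with 91.4%, 88.8%, 84.2% and 70.5% in that order: “late dosing loses contact time”.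

The simulation gives Saturday's > Thursday's > Tuesday's > Sunday's, with 91.4%, 88.9%, 84.1% and 70.4% in that order.

The forecast held, and our order stood. Saturday's left 8.36% of its starting material, so its Da read back is 2.48, below ours. Saturday's stops short of full yield partly through two ingredients of Da, the pairing of initiating radicals and the length of the run: without that pairing it gives 97.4% instead of 91.4%, and in a run ten times as long it gives 97.7%. Take a neighbour of Saturday's with 0.500 equiv of coupling partner: our reckoning of Da does not contain coupling partner, so it stays at 3.01. There coupling partner is the limiting reagent, so we take the smaller of the two limits, 50.0%. Its computed yield is 47.5%.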